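In a one-step world Q and J meet and become G, and 3.00 times the Q at the same J gives 3.00 times the rate. You asked for a quick number on the east flask, so we first test that world against your runs.

| setting | west | south | north | south-east | east |
|---|---|---|---|---|---|
| Q | 300 mM | 180 mM | 300 mM | 900 mM | 2200 mM |
| J | 450 mM | 330 mM | 450 mM | 450 mM | 450 mM |
| L | 1.50 mM | 1.50 mM | 1.50 mM | 1.50 mM | 1.50 mM |
| G |  |  | 150 mM |  |  |
| time |  |  |  |  | 45 h |

- west run (time / h: [G] / mM): 5.6: 75.4; 11: 129.7; 17: 171.9; 22: 194.2; 28: 214.6; 34: 228.5; 39: 236.7; 45: 242.7
- south run (time / h: [G] / mM): 5.6: 45.7; 11: 78.2; 17: 105.5; 22: 121.0; 28: 132.3; 34: 142.5; 39: 147.9; 45: 153.7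
- north run (time / h: [G] / mM): 5.6: 224.2; 11: 270.6; 17: 304.6; 22: 321.5; 28: 337.8; 34: 347.7; 39: 353.9; 45: 360.2
- south-east run (time / h: [G] / mM): 5.6: 207.4; 11: 334.4; 17: 413.8; 22: 442.8; 28: 448.6; 34: 450.2; 39: 449.8; 45: 449.5

(scatter of a reading: 0.9 mM)

- the exponent of [Q] in the starting rate at the charge of the west run (at the point where two percent of the Q have become G) (one fixed amount of G, the same in the runs compared)
- the exponent of [J] in the starting rate at the charge of the west run (at the point where two percent of the Q have become G)
- G in the east run at 45 h, as a share of the Q charged

- Overall: Q + J -> G, with L as catalyst.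
- Constant volume, constant temperature.
- Readings of a species count what is bound in complexes too.
- "The second partner" is J.
- An order is taken over about fifteen percent of the charge, up and down.

We take the first readings of the south-east and west runs, both at 5.6 h, as a measure of their rates, and they stand at a ratio of 2.75, less than 3.00. So we follow one molecule of L round its turn: it waits for a Q, then, loaded, waits for a J. We take the rate as L divided by the length of the turn:

turn = wait for Q + wait for J

Let x be the wait for J over the wait for Q at the west charge. The south-east run has the same J and shorter Q waits, so

ratio of rates = 3.00 × (1 + x) / (1 + 3.00 x)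

This gives x = 0.0475, a reading that carries the scatter of two points, and so a J toll of 0.0453. The J toll, the share of a turn spent waiting for J, is our order in J, and the remainder, 0.955, is our order in Q.

In the east run x at the start grows with Q over J to 0.348, so we expect a start 5.70 times the west rate, twice the south-east start. The south-east run reached 448.6 mM of G from 450 mM of J by 28 h. The east run has 45 h, and J, the limiting reagent, is charged at less than Q, so we expect G to reach the 20.5% of the Q charged that the J allows.

Your forecast gives 0.92 in Q, 0.1 in J and 20.4% for the east run, on the grounds of “almost zero order in J while J is high”. We agree on the east share and part on J, where our 0.0453 stands lower than your 0.1.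

The flask gives 0.97 in Q, 0.046 in J and 20.5% for the east run, with these steps behind it:

    L + Q → LQ (42.48 /M/h)
    LQ + J → G + L (601.2 /M/h)
    L + G → Qi + G (0.1426 /M/h)
    L + Dz → Qi

The south run did not enter the toll of 0.0453, and at its charge x becomes 0.0388. Starting from the west rate of 15.7 mM/h, this gives 9.47 mM/h for the south run, where the flask stands at 9.3 mM/h at the same amount of G.

The runs were generated by integration with made-up constants, noise included.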